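Its constants are assumed; the flask was simulated.

The trap in this flask is to tune the spacing of the substrate portions while the coupling partner still has to come in through the gas.

    substrate + coupling partner ⇌ target (K1 = 460 M⁻¹, k1 = 2.1 M⁻¹ s⁻¹)
    substrate + coupling partner → isomer of the product (k2 = 2.5 M⁻¹ s⁻¹)
    substrate + coupling partner → second isomer (k3 = 4.1 M⁻¹ s⁻¹)
    crystals ⇌ target, rate k4*(cs4 - [target]) while solid is left; crystals form when [target] > cs4 (cs4 = 0.052 M, k4 = 0.67 s⁻¹)
    gas ⇌ coupling partner, rate k5*(csat - [coupling partner]) (k5 = 0.31 s⁻¹, csat = 13 mM)

common to all: substrate 0.11 M (in portions, 2); gas 13 mM (held); time 20 s
- beta: the portions of substrate follow each other after 1.2 s, the first at the start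
- theta: the portions of substrate follow each other after 1.5 s, the first at the start
- zeta: the portions of substrate follow each other after 2.5 s, the first at the start
- gamma: the portions of substrate follow each other after 4.0 s, the first at the start
- delta: the portions of substrate follow each other after 6.0 s, the first at the start

- amount of target at the end, in percent of the substrate charged for beta, theta, zeta, gamma, delta, in this order
- how that number moves from the first to the last of them (falls all the way / falls, then rises / rises, then falls / rises all the way / hardly changes)

- target is meant together with its crystals
- solid, in amounts per volume of the solution: crystals
- at the start none of coupling partner is dissolved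
- "hardly changes" means that all values lie within two and a half points (for a concentration: within two and a half percent of the largest)
- run time (beta): 20 s

To whoever takes over the bench: the flask starts with substrate and no dissolved coupling partner, so I follow what the gas delivers. Every substrate that reacts takes one of three steps with the same two reactants, so the constants divide the turnover, and the forward share going to target, the target share or selectivity, is 24.1%.

As a first guess for the mean substrate over the run I take 0.0825 M. Coupling partner then disappears with a pseudo-first-order constant of 0.718 s⁻¹, faster than the transfer coefficient 0.31 s⁻¹. That ratio is 2.32, so transfer and reaction share the control, and balancing them puts coupling partner near 3.92 mM and the feed at 2.81 mM s⁻¹. Over 20 s, less what stays dissolved, 52.4 mM reacts, about half of the charge, which fits the guess for the mean.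

So at the end of beta I expect 0.115 target, counting the forward step. That is 12.6 mM, less than the solubility 0.052 M, so don't look for crystals.

Leave the spacing alone. I compute it as a correction: while the first portion waits alone, the feed is 2.45 mM s⁻¹ instead of 2.81 mM s⁻¹. Over the 6.0 s of delta this costs 0.49 percentage points, which gives 0.110, and the row hardly changes.

The forecast, a little below my figure, runs from 10.9% to 10.3% and says hardly changes, on the ground that “Delaying the second portion only slightly lowers the early uptake of the coupling partner”.

The simulation gives 11.1%, 11.0%, 11.0%, 10.8% and 10.6%, and the row hardly changes.

In beta at 20.0 s, each step taken net, coupling partner is made 1.05 times as fast as it is used up and stands at 0.00487 M, with 53% of the substrate left, and the target share of the turned-over substrate gives 11.5% against 11.1%. In delta, with 55% of the substrate left at 20.0 s and coupling partner at 0.00476 M, the same share gives 11.0% against 10.6%.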